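**Assumption:** the SMILES has no stereodescriptor and the 3'–8'' biaryl axis of this amentoflavone-type biflavone is not configurationally defined, so the target is treated as achiral and no stereocentre has to be set.

Locants: the apigenin half uses unprimed and singly primed positions (its ring B carries 4'-OH and the link at C3'). The chrysoeriol half uses doubly primed chromone positions (link at C8'') and a triply primed ring B (3'''-OMe, 4'''-OH).

## Retrosynthetic overview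

1. Target 18 comes from silylene-bridged biflavone 16 by desilylation and hydrogenolysis of four benzyl ethers; the methyl ether is never touched.
2. The 3'–8'' biaryl bond of 16 is made by a new intramolecular palladium-catalysed C–H arylation across a di-tert-butylsilylene tether (15). The tether uses the two hydroxyls that flank the biaryl bond in the target (7''-OH and 4'-OH).
3. The tether partners are 8-bromo-7-hydroxyflavone 8 (fragment 1) and 4'-hydroxyflavone 13 (fragment 2). Each is made by Claisen–Schmidt condensation and iodine/DMSO oxidative cyclisation.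
4. Acetophenones 4 and 9 both come from 2,4,6-trihydroxyacetophenone 1; aldehydes 5 and 10 are commercial.
5. Ring order: ring C of the chrysoeriol half, then ring C of the apigenin half, then the temporary seven-membered dioxasilepine ring, which is opened again.

## Route

**Step 1**
Reactants: 1 2,4,6-trihydroxyacetophenone
Product: 2 1-[2,6-dihydroxy-4-(methoxymethoxy)phenyl]ethan-1-one
Conditions: MOMCl (1.0 equiv), iPr2NEt (1.2 equiv), THF, 0 °C
Reagents that add atoms: chloromethyl methyl ether (MOMCl), COCCl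
Why: Williamson-type O-alkylation (MOM protection); the 4-OH is the most acidic and the only hydroxyl not hydrogen-bonded to the acetyl group, so one equivalent reacts there first.

**Step 2**
Reactants: 2 1-[2,6-dihydroxy-4-(methoxymethoxy)phenyl]ethan-1-one
Product: 3 1-[2-(benzyloxy)-6-hydroxy-4-(methoxymethoxy)phenyl]ethan-1-one
Conditions: BnBr (1.05 equiv), K2CO3 (1.1 equiv), DMF, rt
Reagents that add atoms: benzyl bromide, BrCc1ccccc1
Why: Williamson ether synthesis; the two hydroxyls of 2 are equivalent, and after the first benzylation the remaining one is chelated to the carbonyl and alkylates much more slowly.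

**Step 3**
Reactants: 3 1-[2-(benzyloxy)-6-hydroxy-4-(methoxymethoxy)phenyl]ethan-1-one
Product: 4 1-[6-(benzyloxy)-3-bromo-2-hydroxy-4-(methoxymethoxy)phenyl]ethan-1-one
Conditions: NBS (1.0 equiv), CH2Cl2, −20 to 0 °C
Reagents that add atoms: N-bromosuccinimide, O=C1CCC(=O)N1Br
Why: electrophilic aromatic bromination; C3 (ortho to the free phenol) is less hindered than C5 (flanked by OMOM and OBn), the selectivity expected by analogy with 2-hydroxy-4,6-dimethoxyacetophenone.

**Step 4**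
Reactants: 4 1-[6-(benzyloxy)-3-bromo-2-hydroxy-4-(methoxymethoxy)phenyl]ethan-1-one, 5 4-(benzyloxy)-3-methoxybenzaldehyde
Product: 6 (E)-1-[6-(benzyloxy)-3-bromo-2-hydroxy-4-(methoxymethoxy)phenyl]-3-[4-(benzyloxy)-3-methoxyphenyl]prop-2-en-1-one
Conditions: KOH (50% aq.), EtOH/THF, rt
Reagents that add atoms: none
Why: Claisen–Schmidt aldol condensation; the aldehyde has no α-hydrogen and dehydration gives the thermodynamic E enone, while MOM, benzyl and aryl bromide are stable to base.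

**Step 5**
Reactants: 6 (E)-1-[6-(benzyloxy)-3-bromo-2-hydroxy-4-(methoxymethoxy)phenyl]-3-[4-(benzyloxy)-3-methoxyphenyl]prop-2-en-1-one
Product: 8 5-(benzyloxy)-2-[4-(benzyloxy)-3-methoxyphenyl]-8-bromo-7-hydroxy-4H-chromen-4-one, via 7-O-MOM bromoflavone 7 (not isolated)
Conditions: I2 (10 mol %), DMSO, 120 °C; aq. Na2S2O3 work-up; then 3% HCl in MeOH, THF, 45 °C
Reagents that add atoms: none
Why: iodine/DMSO oxidative cyclisation of a 2'-hydroxychalcone (oxa-Michael closure through the only free hydroxyl, next to the bromine, so bromine ends at C8), followed by acid-catalysed MOM acetal exchange that leaves the benzyl ethers intact.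

**Step 6**
Reactants: 1 2,4,6-trihydroxyacetophenone
Product: 9 1-[2,4-bis(benzyloxy)-6-hydroxyphenyl]ethan-1-one
Conditions: BnBr (2.1 equiv), K2CO3 (2.2 equiv), DMF, rt
Reagents that add atoms: benzyl bromide, BrCc1ccccc1
Why: Williamson ether synthesis; the third hydroxyl stays free because it is chelated to the carbonyl.

**Step 7**
Reactants: 9 1-[2,4-bis(benzyloxy)-6-hydroxyphenyl]ethan-1-one, 10 4-(methoxymethoxy)benzaldehyde
Product: 11 (E)-1-[2,4-bis(benzyloxy)-6-hydroxyphenyl]-3-[4-(methoxymethoxy)phenyl]prop-2-en-1-one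
Conditions: KOH (50% aq.), EtOH/THF, rt
Reagents that add atoms: none
Why: Claisen–Schmidt aldol condensation giving the E chalcone; the MOM ether keeps the aldehyde electrophilic by preventing phenoxide formation.

**Step 8**
Reactants: 11 (E)-1-[2,4-bis(benzyloxy)-6-hydroxyphenyl]-3-[4-(methoxymethoxy)phenyl]prop-2-en-1-one
Product: 13 5,7-bis(benzyloxy)-2-(4-hydroxyphenyl)-4H-chromen-4-one, via 4'-O-MOM flavone 12 (not isolated)
Conditions: I2 (10 mol %), DMSO, 120 °C; aq. Na2S2O3 work-up; then 3% HCl in MeOH, THF, 45 °C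
Reagents that add atoms: none
Why: iodine/DMSO oxidative cyclisation of the 2'-hydroxychalcone to the flavone, then acid-catalysed MOM removal to free only the 4'-OH.

**Step 9**
Reactants: 8 5-(benzyloxy)-2-[4-(benzyloxy)-3-methoxyphenyl]-8-bromo-7-hydroxy-4H-chromen-4-one, 13 5,7-bis(benzyloxy)-2-(4-hydroxyphenyl)-4H-chromen-4-one
Product: 15 {[5-(benzyloxy)-2-(4-benzyloxy-3-methoxyphenyl)-8-bromo-4-oxo-4H-chromen-7-yl]oxy}{4-[5,7-bis(benzyloxy)-4-oxo-4H-chromen-2-yl]phenoxy}di-tert-butylsilane, via aryloxysilyl triflate 14 (not isolated)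
Conditions: tBu2Si(OTf)2 (1.05 equiv), 2,6-lutidine (3 equiv), CH2Cl2, −40 to 0 °C (8 added slowly); then 13, DMAP (20 mol %), 0 to 35 °C
Reagents that add atoms: di-tert-butylsilyl bis(trifluoromethanesulfonate), CC(C)(C)[Si](OS(=O)(=O)C(F)(F)F)(OS(=O)(=O)C(F)(F)F)C(C)(C)C
Why: sequential O-silylation (silylene ketal formation); the hindered bromophenol takes the first, very reactive triflate, and the now bulky monotriflate resists a second hindered phenol but accepts the unhindered 4'-phenol under DMAP catalysis.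

**Step 10**
Reactants: 15 {[5-(benzyloxy)-2-(4-benzyloxy-3-methoxyphenyl)-8-bromo-4-oxo-4H-chromen-7-yl]oxy}{4-[5,7-bis(benzyloxy)-4-oxo-4H-chromen-2-yl]phenoxy}di-tert-butylsilane
Product: 16 silylene-bridged biflavone: C8'' of the chrysoeriol half (5''-OBn, 4'''-OBn, 3'''-OMe) bonded to C3' of the apigenin half (5,7-di-OBn), with O7'' and O4' joined through Si(t-Bu)2 in a 6,6-di-tert-butyldibenzo[d,f][1,3,2]dioxasilepine ring
Conditions: Pd(OAc)2 (10 mol %), PCy3·HBF4 (20 mol %), PivOH (30 mol %), Cs2CO3 (2 equiv), 4 Å MS, mesitylene, 130 °C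
Reagents that add atoms: none
Why: Proposed new method: silicon-tethered intramolecular palladium-catalysed C–H arylation between two flavones, in which zerovalent palladium inserts into the C8''–Br bond, bromide is exchanged for pivalate on divalent palladium, pivalate-assisted concerted metalation–deprotonation of the C3'–H bond ortho to the silyloxy group (C3' and C5' are equivalent, so there is no regiochemical choice) closes an eight-membered palladacycle favoured by the gem-di-tert-butyl effect, and reductive elimination forms the 3'–8'' bond inside a seven-membered dioxasilepine; the closest known reaction type is the pivalate-assisted palladium-catalysed C–H arylation of simple (2-bromoaryloxy)(aryloxy)di-tert-butylsilanes to unsymmetrical 2,2'-biphenols, which has not been shown on chromones, on a bromide flanked by two oxygen substituents, or for a biflavone linkage.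

**Step 11**
Reactants: 16 silylene-bridged biflavone
Product: 17 5-(benzyloxy)-2-[4-(benzyloxy)-3-methoxyphenyl]-8-{5-[5,7-bis(benzyloxy)-4-oxo-4H-chromen-2-yl]-2-hydroxyphenyl}-7-hydroxy-4H-chromen-4-one
Conditions: HF·pyridine, THF/pyridine, 0 °C to rt
Reagents that add atoms: none
Why: fluoride-driven cleavage of both aryl Si–O bonds (desilylation); benzyl and methyl ethers and the chromones are inert.

**Step 12**
Reactants: 17 5-(benzyloxy)-2-[4-(benzyloxy)-3-methoxyphenyl]-8-{5-[5,7-bis(benzyloxy)-4-oxo-4H-chromen-2-yl]-2-hydroxyphenyl}-7-hydroxy-4H-chromen-4-one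
Product: 18 8-[5-(5,7-dihydroxy-4-oxo-4H-chromen-2-yl)-2-hydroxyphenyl]-5,7-dihydroxy-2-(4-hydroxy-3-methoxyphenyl)-4H-chromen-4-one (target, CNP0179340.0)
Conditions: H2 (1 atm), 10% Pd/C, THF/MeOH, rt
Reagents that add atoms: none
Why: catalytic hydrogenolysis of the four benzyl ethers; the aryl methyl ether is untouched and the chromone C2=C3 bonds are reduced much more slowly, so the reaction is stopped at full debenzylation.

## Compound list

1 | 2,4,6-trihydroxyacetophenone | CC(=O)c1c(O)cc(O)cc1O | starting material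
2 | 1-[2,6-dihydroxy-4-(methoxymethoxy)phenyl]ethan-1-one | CC(=O)c1c(O)cc(OCOC)cc1O | intermediate
3 | 1-[2-(benzyloxy)-6-hydroxy-4-(methoxymethoxy)phenyl]ethan-1-one | CC(=O)c1c(O)cc(OCOC)cc1OCc1ccccc1 | intermediate
4 | 1-[6-(benzyloxy)-3-bromo-2-hydroxy-4-(methoxymethoxy)phenyl]ethan-1-one | CC(=O)c1c(O)c(Br)c(OCOC)cc1OCc1ccccc1 | intermediate
5 | 4-(benzyloxy)-3-methoxybenzaldehyde | COc1cc(C=O)ccc1OCc1ccccc1 | starting material
6 | (E)-1-[6-(benzyloxy)-3-bromo-2-hydroxy-4-(methoxymethoxy)phenyl]-3-[4-(benzyloxy)-3-methoxyphenyl]prop-2-en-1-one | COCOc1cc(OCc2ccccc2)c(C(=O)/C=C/c2ccc(OCc3ccccc3)c(OC)c2)c(O)c1Br | intermediate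
7 | 5-(benzyloxy)-2-[4-(benzyloxy)-3-methoxyphenyl]-8-bromo-7-(methoxymethoxy)-4H-chromen-4-one | COCOc1cc(OCc2ccccc2)c2c(=O)cc(-c3ccc(OCc4ccccc4)c(OC)c3)oc2c1Br | intermediate
8 | 5-(benzyloxy)-2-[4-(benzyloxy)-3-methoxyphenyl]-8-bromo-7-hydroxy-4H-chromen-4-one | Oc1cc(OCc2ccccc2)c2c(=O)cc(-c3ccc(OCc4ccccc4)c(OC)c3)oc2c1Br | intermediate
9 | 1-[2,4-bis(benzyloxy)-6-hydroxyphenyl]ethan-1-one | CC(=O)c1c(O)cc(OCc2ccccc2)cc1OCc1ccccc1 | intermediate
10 | 4-(methoxymethoxy)benzaldehyde | COCOc1ccc(C=O)cc1 | starting material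
11 | (E)-1-[2,4-bis(benzyloxy)-6-hydroxyphenyl]-3-[4-(methoxymethoxy)phenyl]prop-2-en-1-one | COCOc1ccc(/C=C/C(=O)c2c(O)cc(OCc3ccccc3)cc2OCc2ccccc2)cc1 | intermediate
12 | 5,7-bis(benzyloxy)-2-[4-(methoxymethoxy)phenyl]-4H-chromen-4-one | COCOc1ccc(-c2cc(=O)c3c(OCc4ccccc4)cc(OCc4ccccc4)cc3o2)cc1 | intermediate
13 | 5,7-bis(benzyloxy)-2-(4-hydroxyphenyl)-4H-chromen-4-one | Oc1ccc(-c2cc(=O)c3c(OCc4ccccc4)cc(OCc4ccccc4)cc3o2)cc1 | intermediate
14 | {[5-(benzyloxy)-2-(4-benzyloxy-3-methoxyphenyl)-8-bromo-4-oxo-4H-chromen-7-yl]oxy}di-tert-butylsilyl trifluoromethanesulfonate | CC(C)(C)[Si](Oc1cc(OCc2ccccc2)c2c(=O)cc(-c3ccc(OCc4ccccc4)c(OC)c3)oc2c1Br)(OS(=O)(=O)C(F)(F)F)C(C)(C)C | intermediate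
15 | {[5-(benzyloxy)-2-(4-benzyloxy-3-methoxyphenyl)-8-bromo-4-oxo-4H-chromen-7-yl]oxy}{4-[5,7-bis(benzyloxy)-4-oxo-4H-chromen-2-yl]phenoxy}di-tert-butylsilane | CC(C)(C)[Si](Oc1cc(OCc2ccccc2)c2c(=O)cc(-c3ccc(OCc4ccccc4)c(OC)c3)oc2c1Br)(Oc1ccc(-c2cc(=O)c3c(OCc4ccccc4)cc(OCc4ccccc4)cc3o2)cc1)C(C)(C)C | intermediate
16 | silylene-bridged biflavone (C8''–C3' bond; O7''–Si(t-Bu)2–O4' dioxasilepine; 5''-OBn, 4'''-OBn, 3'''-OMe, 5,7-di-OBn) | CC(C)(C)[Si]1(C(C)(C)C)Oc2ccc(-c3cc(=O)c4c(OCc5ccccc5)cc(OCc5ccccc5)cc4o3)cc2-c2c(O1)cc(OCc3ccccc3)c3c(=O)cc(-c4ccc(OCc5ccccc5)c(OC)c4)oc23 | intermediate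
17 | 5-(benzyloxy)-2-[4-(benzyloxy)-3-methoxyphenyl]-8-{5-[5,7-bis(benzyloxy)-4-oxo-4H-chromen-2-yl]-2-hydroxyphenyl}-7-hydroxy-4H-chromen-4-one | Oc1ccc(-c2cc(=O)c3c(OCc4ccccc4)cc(OCc4ccccc4)cc3o2)cc1-c1c(O)cc(OCc2ccccc2)c2c(=O)cc(-c3ccc(OCc4ccccc4)c(OC)c3)oc12 | intermediate
18 | 8-[5-(5,7-dihydroxy-4-oxo-4H-chromen-2-yl)-2-hydroxyphenyl]-5,7-dihydroxy-2-(4-hydroxy-3-methoxyphenyl)-4H-chromen-4-one | COc1cc(-c2cc(=O)c3c(O)cc(O)c(-c4cc(-c5cc(=O)c6c(O)cc(O)cc6o5)ccc4O)c3o2)ccc1O | target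

## Step count

Total: 12 steps. Longest linear sequence: 9 steps (steps 1, 2, 3, 4, 5, 9, 10, 11, 12); steps 6–8 form the second branch, which joins at step 9.

## Steps most likely to fail, with fallbacks

**Step 10 (the proposed new C–H arylation).** Risks are slow oxidative addition at the doubly ortho-oxygenated bromide, reduction of the C–Br bond, and loss of the tether at 130 °C.

The fallback uses only known chemistry, sets out from 13 and 8, and comes back to the route at 18. Phenol 13 is brominated ortho to the hydroxyl (Br2, tert-butylamine, toluene, −70 °C; amine-directed ortho-bromination of phenols) to give 5,7-bis(benzyloxy)-2-(3-bromo-4-hydroxyphenyl)-4H-chromen-4-one F1. Benzylation (BnBr, K2CO3, DMF) gives 5,7-bis(benzyloxy)-2-[4-(benzyloxy)-3-bromophenyl]-4H-chromen-4-one F2. Miyaura borylation (B2pin2, PdCl2(dppf), KOAc, dioxane, 90 °C) gives 5,7-bis(benzyloxy)-2-[4-(benzyloxy)-3-(4,4,5,5-tetramethyl-1,3,2-dioxaborolan-2-yl)phenyl]-4H-chromen-4-one F3. Separately, 8 is benzylated (BnBr, K2CO3, DMF) to 5,7-bis(benzyloxy)-2-[4-(benzyloxy)-3-methoxyphenyl]-8-bromo-4H-chromen-4-one F4. Suzuki–Miyaura coupling of F3 with F4 (Pd(OAc)2, SPhos, K3PO4, toluene/water, 100 °C) gives the hexa-O-benzyl 3'–8'' biflavone F5, and hydrogenolysis (H2, 10% Pd/C, THF/MeOH) gives 18.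

**Step 9 (unsymmetrical silylene tether).** Risks are symmetrical bis(aryloxy)silanes and hydrolysis of the silyl triflate 14.

The fallback sets out from 8 and comes back at 15, building the tether through isolable silanes instead of a one-pot bis-triflate sequence. Phenol 8 is silylated with tBu2SiHCl (imidazole, DMF) to {[5-(benzyloxy)-2-(4-benzyloxy-3-methoxyphenyl)-8-bromo-4-oxo-4H-chromen-7-yl]oxy}di-tert-butylsilane F6. The Si–H bond is chlorinated (CuCl2, cat. CuI, THF, rt) to the corresponding chloro(di-tert-butyl)silyl ether F7. The sodium salt of 13 (NaH, DMF, 50 °C) then displaces chloride to give 15.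

**Step 3 (regioselective bromination).** The risk is bromination at C5 (para to the free hydroxyl) or dibromination.

The fallback sets out from 3 and comes back at 7, moving the bromination to the flavone stage. Fully O-alkylated 5,7-dioxygenated flavones are reported to undergo electrophilic halogenation at C8. Ketone 3 is condensed with 5 (KOH, EtOH/THF) to (E)-1-[2-(benzyloxy)-6-hydroxy-4-(methoxymethoxy)phenyl]-3-[4-(benzyloxy)-3-methoxyphenyl]prop-2-en-1-one F8. This is cyclised (I2 10 mol %, DMSO, 120 °C; any 7-O-MOM lost is restored with MOMCl/iPr2NEt) to 5-(benzyloxy)-2-[4-(benzyloxy)-3-methoxyphenyl]-7-(methoxymethoxy)-4H-chromen-4-one F9. Bromination (NBS, DMF, rt) gives 7, which is carried to 8 by the acid treatment of step 5.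

## Further compounds

F1 | step 10 | 5,7-bis(benzyloxy)-2-(3-bromo-4-hydroxyphenyl)-4H-chromen-4-one | Oc1ccc(-c2cc(=O)c3c(OCc4ccccc4)cc(OCc4ccccc4)cc3o2)cc1Br
F2 | step 10 | 5,7-bis(benzyloxy)-2-[4-(benzyloxy)-3-bromophenyl]-4H-chromen-4-one | Brc1cc(-c2cc(=O)c3c(OCc4ccccc4)cc(OCc4ccccc4)cc3o2)ccc1OCc1ccccc1
F3 | step 10 | 5,7-bis(benzyloxy)-2-[4-(benzyloxy)-3-(4,4,5,5-tetramethyl-1,3,2-dioxaborolan-2-yl)phenyl]-4H-chromen-4-one | CC1(C)OB(OC1(C)C)c1cc(-c2cc(=O)c3c(OCc4ccccc4)cc(OCc4ccccc4)cc3o2)ccc1OCc1ccccc1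
F4 | step 10 | 5,7-bis(benzyloxy)-2-[4-(benzyloxy)-3-methoxyphenyl]-8-bromo-4H-chromen-4-one | COc1cc(-c2cc(=O)c3c(OCc4ccccc4)cc(OCc4ccccc4)c(Br)c3o2)ccc1OCc1ccccc1
F5 | step 10 | hexa-O-benzyl 3'–8'' biflavone (5,7,4'-tri-OBn apigenin half; 5'',7'',4'''-tri-OBn, 3'''-OMe chrysoeriol half) | COc1cc(-c2cc(=O)c3c(OCc4ccccc4)cc(OCc4ccccc4)c(-c4cc(-c5cc(=O)c6c(OCc7ccccc7)cc(OCc7ccccc7)cc6o5)ccc4OCc4ccccc4)c3o2)ccc1OCc1ccccc1
F6 | step 9 | {[5-(benzyloxy)-2-(4-benzyloxy-3-methoxyphenyl)-8-bromo-4-oxo-4H-chromen-7-yl]oxy}di-tert-butylsilane | CC(C)(C)[SiH](Oc1cc(OCc2ccccc2)c2c(=O)cc(-c3ccc(OCc4ccccc4)c(OC)c3)oc2c1Br)C(C)(C)C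
F7 | step 9 | {[5-(benzyloxy)-2-(4-benzyloxy-3-methoxyphenyl)-8-bromo-4-oxo-4H-chromen-7-yl]oxy}di-tert-butylchlorosilane | CC(C)(C)[Si](Cl)(Oc1cc(OCc2ccccc2)c2c(=O)cc(-c3ccc(OCc4ccccc4)c(OC)c3)oc2c1Br)C(C)(C)C
F8 | step 3 | (E)-1-[2-(benzyloxy)-6-hydroxy-4-(methoxymethoxy)phenyl]-3-[4-(benzyloxy)-3-methoxyphenyl]prop-2-en-1-one | COCOc1cc(O)c(C(=O)/C=C/c2ccc(OCc3ccccc3)c(OC)c2)c(OCc2ccccc2)c1
F9 | step 3 | 5-(benzyloxy)-2-[4-(benzyloxy)-3-methoxyphenyl]-7-(methoxymethoxy)-4H-chromen-4-one | COCOc1cc(OCc2ccccc2)c2c(=O)cc(-c3ccc(OCc4ccccc4)c(OC)c3)oc2c1
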